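Retrosynthetic overview

1. Numbering: C1 ketone, C2=C3 enone (CH3 on C3), cyclobutane C4–C5–C11–C10 (CH3 on C10), bridge C5–C6(CH3, CH2O)–C7(O)–C8–C9(O)–C10. The three angelates go on last in two stages (the primary hydroxyl of triol 25, then both secondary ones); the trans C7/C9 diol comes from two relayed hydroxyl-directed reductions of a C7/C9 diketone.
2. The cyclobutane is closed last, at C10–C11, by oxidative coupling of the C1 and C9 ketone enolates (the two carbonyls are 1,4-related across that bond).
3. Key disconnection: C2–C3 and C4–C5, made together by an intramolecular Diels–Alder reaction of a 2-silyloxydiene (C2=C1–C11=C5) with a cyclopropene (C3=C4, third ring atom C10). This closes the six-membered enone ring and the seven-membered ring at once from an open chain.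
4. Enabling feature: C10 is bonded to C4, is alpha to the C9 oxygen, and stands 1,5 to C1=O through C2–C3. A temporary C3–C10 bond can therefore be carried (cyclopropene strain drives the cycloaddition) and then cut by a retro-Michael reaction, which makes C2=C3 and frees C10 as an enolate for the cyclobutane closure.
5. The open chain 20 comes from alkyne 11 (C6 centre: Sharpless epoxidation, then alkynylalane opening) and cyclopropene acid 16 (C10 centre: rhodium-catalysed cyclopropenation), joined at C8–C9.

Key step: step 14

Remark: the three ester groups are read as (Z)-2-methylbut-2-enoates (angelates), as the double-bond descriptors of the SMILES require.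

Route

Step 1
Reactants: 1 3-methylbut-2-en-1-yl acetate
Product: 2 (E)-4-hydroxy-3-methylbut-2-en-1-yl acetate
Conditions: SeO2 (cat.), t-BuOOH, salicylic acid (cat.), CH2Cl2, rt
Reagents that add atoms: tert-butyl hydroperoxide, CC(C)(C)OO
Why: SeO2 allylic oxidation (ene reaction, then 2,3-sigmatropic shift) hydroxylates the methyl group trans to the chain, so the E allylic alcohol should result.

Step 2
Reactants: 2 (E)-4-hydroxy-3-methylbut-2-en-1-yl acetate
Product: 3 (E)-4-[(tert-butyldimethylsilyl)oxy]-3-methylbut-2-en-1-yl acetate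
Conditions: TBSCl, imidazole, DMF, rt
Reagents that add atoms: tert-butyldimethylsilyl chloride, CC(C)(C)[Si](C)(C)Cl
Why: Standard silylation of a primary alcohol; the acetate is untouched.

Step 3
Reactants: 3 (E)-4-[(tert-butyldimethylsilyl)oxy]-3-methylbut-2-en-1-yl acetate
Product: 4 (E)-4-[(tert-butyldimethylsilyl)oxy]-3-methylbut-2-en-1-ol
Conditions: K2CO3, MeOH, 0 °C
Reagents that add atoms: none
Why: Transesterification removes the acetate and leaves the silyl ether, which places the free hydroxyl on the CH= side as the epoxidation needs.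

Step 4
Reactants: 4 (E)-4-[(tert-butyldimethylsilyl)oxy]-3-methylbut-2-en-1-ol
Product: 5 [(2S,3S)-3-{[(tert-butyldimethylsilyl)oxy]methyl}-3-methyloxiran-2-yl]methanol
Conditions: Ti(OiPr)4, L-(+)-diethyl tartrate, t-BuOOH, 4 Å MS, CH2Cl2, −20 °C
Reagents that add atoms: tert-butyl hydroperoxide, CC(C)(C)OO
Why: Sharpless asymmetric epoxidation of a geraniol-type trisubstituted E allylic alcohol; the tartrate ligand selects the alkene face and should give the (2S,3S) epoxide as geraniol does.

Step 5
Reactants: 5 [(2S,3S)-3-{[(tert-butyldimethylsilyl)oxy]methyl}-3-methyloxiran-2-yl]methanol; 6 ethynyltrimethylsilane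
Product: 7 (2R,3R)-3-{[(tert-butyldimethylsilyl)oxy]methyl}-3-methyl-5-(trimethylsilyl)pent-4-yne-1,2-diol
Conditions: 6, n-BuLi, toluene, −78 °C; Et2AlCl, 0 °C; then 5, 0 °C to rt; aq. potassium sodium tartrate work-up
Reagents that add atoms: none
Why: Opening of a 2,3-epoxy alcohol by an alkynylaluminium reagent at the tertiary, distal epoxide carbon with inversion; this turns the epoxide stereocentre into the quaternary C6 centre.

Step 6
Reactants: 7 (2R,3R)-3-{[(tert-butyldimethylsilyl)oxy]methyl}-3-methyl-5-(trimethylsilyl)pent-4-yne-1,2-diol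
Product: 8 (2R)-2-{[(tert-butyldimethylsilyl)oxy]methyl}-2-methyl-4-(trimethylsilyl)but-3-ynal
Conditions: NaIO4, THF/pH 7 buffer, 0 °C
Reagents that add atoms: none
Why: Periodate glycol cleavage gives the aldehyde; its alpha-carbon is quaternary and cannot epimerise.

Step 7
Reactants: 8 (2R)-2-{[(tert-butyldimethylsilyl)oxy]methyl}-2-methyl-4-(trimethylsilyl)but-3-ynal; 9 1-(triphenyl-λ5-phosphanylidene)propan-2-one
Product: 10 (3E,5R)-5-{[(tert-butyldimethylsilyl)oxy]methyl}-5-methyl-7-(trimethylsilyl)hept-3-en-6-yn-2-one
Conditions: PhMe, 100 °C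
Reagents that add atoms: none
Why: Wittig olefination with a stabilised ylide should give the E enone (C5=C11 and C1, C2).

Step 8
Reactants: 10 (3E,5R)-5-{[(tert-butyldimethylsilyl)oxy]methyl}-5-methyl-7-(trimethylsilyl)hept-3-en-6-yn-2-one
Product: 11 (3E,5R)-5-{[(tert-butyldimethylsilyl)oxy]methyl}-5-methylhept-3-en-6-yn-2-one
Conditions: K2CO3, MeOH, 0 °C
Reagents that add atoms: none
Why: Methanolysis of the alkynyl C–Si bond frees the terminal alkyne; the alkyl silyl ether is stable to these conditions.

Step 9
Reactants: 12 methyl 2-methyl-3-oxobutanoate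
Product: 13 methyl 2-diazopropanoate
Conditions: 4-acetamidobenzenesulfonyl azide, DBU, MeCN, 0 °C to rt
Reagents that add atoms: 4-acetamidobenzenesulfonyl azide, CC(=O)Nc1ccc(cc1)S(=O)(=O)N=[N+]=[N-]
Why: Deacylative Regitz diazo transfer: the acetyl group leaves on the sulfonamide nitrogen.

Step 10
Reactants: 13 methyl 2-diazopropanoate; 14 propyne
Product: 15 methyl (1R)-1,2-dimethylcycloprop-2-ene-1-carboxylate
Conditions: Rh2(S-PTTL)3(TPA) (0.5 mol %; PTTL = N-phthaloyl-tert-leucinate, TPA = triphenylacetate), 14 (excess), hexanes, −78 °C, slow addition of 13; the enantiomeric catalyst is taken if the sense of induction proves opposite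
Reagents that add atoms: none
Why: Enantioselective rhodium-carbene cyclopropenation of a terminal alkyne with an alpha-alkyl diazoester at low temperature (which suppresses beta-hydride migration); the chiral carboxylate ligands set the C10 centre.

Step 11
Reactants: 15 methyl (1R)-1,2-dimethylcycloprop-2-ene-1-carboxylate
Product: 16 (1R)-1,2-dimethylcycloprop-2-ene-1-carboxylic acid
Conditions: LiOH, THF/MeOH/H2O, rt; then 1 M HCl to pH 3
Reagents that add atoms: lithium hydroxide, [Li+].[OH-]
Why: Saponification; the quaternary stereocentre cannot epimerise.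

Step 12
Reactants: 16 (1R)-1,2-dimethylcycloprop-2-ene-1-carboxylic acid; 11 (3E,5R)-5-{[(tert-butyldimethylsilyl)oxy]methyl}-5-methylhept-3-en-6-yn-2-one
Product: 19 (3E,5S,6E)-5-{[(tert-butyldimethylsilyl)oxy]methyl}-8-[(1R)-1,2-dimethylcycloprop-2-en-1-yl]-6-methoxy-5-methylocta-3,6-diene-2,8-dione, via acid chloride 17 (not isolated), via ynone 18 (not isolated)
Conditions: 16, 1-chloro-N,N,2-trimethylprop-1-en-1-amine, CH2Cl2, 0 °C; then 11, CuI (5 mol %), Et3N, THF, 0 °C to rt; then MeOH, PBu3 (10 mol %), rt
Reagents that add atoms: methanol, CO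
Why: Neutral acid chloride formation, copper-catalysed acylation of the terminal alkyne (C8–C9 bond), then phosphine-catalysed oxa-Michael addition of methanol to the ynone; the last makes C8 vinylic (no acidic C8–H later) and should give the E isomer with C6 cis to the acyl group.

Step 13
Reactants: 19 (3E,5S,6E)-5-{[(tert-butyldimethylsilyl)oxy]methyl}-8-[(1R)-1,2-dimethylcycloprop-2-en-1-yl]-6-methoxy-5-methylocta-3,6-diene-2,8-dione
Product: 20 (2E,4S,5E)-4-{[(tert-butyldimethylsilyl)oxy]methyl}-1-[(1R)-1,2-dimethylcycloprop-2-en-1-yl]-3-methoxy-4-methyl-7-[(triethylsilyl)oxy]octa-2,5,7-trien-1-one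
Conditions: TESOTf, Et3N, CH2Cl2, −78 °C
Reagents that add atoms: triethylsilyl trifluoromethanesulfonate, CC[Si](CC)(CC)OS(=O)(=O)C(F)(F)F
Why: Soft enolisation of the methyl ketone, the only enolisable site (C11 is vinylic, C10 and C6 are quaternary), gives the 2-silyloxydiene.

Step 14
Reactants: 20 (2E,4S,5E)-4-{[(tert-butyldimethylsilyl)oxy]methyl}-1-[(1R)-1,2-dimethylcycloprop-2-en-1-yl]-3-methoxy-4-methyl-7-[(triethylsilyl)oxy]octa-2,5,7-trien-1-one
Product: 22 cis-fused bicyclic enone (10,11-seco tricycle; C10 epimers), via Diels–Alder adduct 21 (not isolated)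
Conditions: PhMe (0.005 M), BHT, 70 °C; then MeOH, K2CO3, 0 °C to rt
Reagents that add atoms: none
Why: Heating brings the electron-rich 2-silyloxydiene onto the strained cyclopropene in a concerted suprafacial [4π+2π] cycloaddition (type 1 intramolecular Diels–Alder reaction; cyclopropenes are established strained dienophiles) that forms C2–C3 and C4–C5, the six-membered ring closing as the cycloaddition ring and the seven-membered ring (C4–C5–C6–C7–C8–C9–C10) as the tether ring of the same event. Methanolysis of the silyl enol ether then gives the C1 ketone, whose enolate toward C2 expels the C10 enolate of the vinylogous ester in an E1cB retro-Michael opening of the acyl cyclopropane, driven by release of ring strain, so the temporary C3–C10 bond is lost and C2=C3 becomes the enone double bond. C4 is set by the (R)-C10 centre, because the tether forces the diene onto the ring face that carries the acyl group; C5 follows from C4 through the endo-type, cis-fused closure (C10 under the diene), which the three-atom C7–C9 link with its cis-disposed C7=C8 bond should enforce, so the C5/C6 relation rests on the pairing of the two pre-set centres C6 and C10; C10 itself is left as an epimer mixture that is made planar again in step 15. Regioselectivity (C4, not the methyl-bearing C3, bonds to the hindered C5; C3 goes to the free CH2 terminus C2) is fixed by the tether length, and high dilution with a radical inhibitor holds back intermolecular cycloaddition and dimerisation of the cyclopropene.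

Step 15
Reactants: 22 cis-fused bicyclic enone (C10 epimers)
Product: 23 tricyclic enone with C7 methyl enol ether and C6 CH2OTBS
Conditions: LiN(iPr)2 (2.3 equiv), THF, −78 °C; then CuCl2 (2.5 equiv), DMF, −78 °C to rt
Reagents that add atoms: none
Why: Kinetic double deprotonation gives the cross-conjugated enolate at C11 and the alpha-prime enolate at C10 (C8 is vinylic and C6 quaternary, so there is no other site), and oxidation by divalent copper couples the two alpha-carbons (intramolecular oxidative enolate coupling of a 1,6-dicarbonyl to a 1,2-diacylcyclobutane); with C10 axial on C4 in the cis-fused bicycle the bond can form on one face only, which sets C10 and C11.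

Step 16
Reactants: 23 tricyclic enone with C7 methyl enol ether and C6 CH2OTBS
Product: 24 6-(hydroxymethyl) tricyclic 1,7,9-trione
Conditions: 1 M HCl, THF, rt
Reagents that add atoms: water, O
Why: Acid hydrolysis of the vinylogous ester to the 1,3-diketone and of the silyl ether; the stereocentres are quaternary or cyclobutane bridgeheads and do not epimerise.

Step 17
Reactants: 24 6-(hydroxymethyl) tricyclic 1,7,9-trione
Product: 25 7,9-dihydroxy-6-(hydroxymethyl) tricyclic enone (triol)
Conditions: Me4NBH(OAc)3 (8 equiv), MeCN/AcOH (1:1), −30 °C to rt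
Reagents that add atoms: none
Why: Hydroxyl-directed (Evans–Saksena) reduction: the CH2OH-bound acetoxyborohydride delivers hydride to C7 from its own face (C7–OH anti to CH2OH), then the C7–O-bound borohydride delivers hydride to C9 (C9–OH anti to C7–OH), which should give the trans 7,9-diol while the enone, lacking a beta-hydroxyl, is not reduced.

Step 18
Reactants: 25 7,9-dihydroxy-6-(hydroxymethyl) tricyclic enone (triol); 26 (Z)-2-methylbut-2-enoic anhydride
Product: 27 tricyclic enone 7,9-diol with the C6 CH2OH esterified as the (Z)-2-methylbut-2-enoate (primary mono-angelate)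
Conditions: LiN(SiMe3)2 (1.05 equiv), THF, −78 °C; then 26 (1.05 equiv), −78 to −40 °C; aq. NH4Cl
Reagents that add atoms: none
Why: Acylation of a lithium alkoxide by angelic anhydride, each molecule of which gives up one acyl group and leaves as lithium angelate; the alkoxides exchange protons fast, the primary oxygen is the least hindered and should be esterified first, and without a nucleophilic amine catalyst the Z double bond should not isomerise to the tiglate.

Step 19
Reactants: 27 tricyclic enone 7,9-diol with the C6 CH2OH esterified as the (Z)-2-methylbut-2-enoate (primary mono-angelate); 26 (Z)-2-methylbut-2-enoic anhydride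
Product: 28 CNP0266467.1 (triangelate)
Conditions: LiN(SiMe3)2 (2.2 equiv), THF, −78 °C; then 26 (3 equiv), −78 to 0 °C; aq. NH4Cl
Reagents that add atoms: none
Why: The same alkoxide acylation, now forced with excess anhydride up to 0 °C on the two hindered secondary alkoxides at C7 and C9 (one molecule of anhydride is spent per ester formed), under conditions that should again leave the angelate geometry and the enone untouched.

Compound list

1 | 3-methylbut-2-en-1-yl acetate (prenyl acetate) | CC(C)=CCOC(C)=O | starting material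
2 | (E)-4-hydroxy-3-methylbut-2-en-1-yl acetate | CC(=O)OC/C=C(\C)CO | intermediate
3 | (E)-4-[(tert-butyldimethylsilyl)oxy]-3-methylbut-2-en-1-yl acetate | CC(=O)OC/C=C(\C)CO[Si](C)(C)C(C)(C)C | intermediate
4 | (E)-4-[(tert-butyldimethylsilyl)oxy]-3-methylbut-2-en-1-ol | OC/C=C(\C)CO[Si](C)(C)C(C)(C)C | intermediate
5 | [(2S,3S)-3-{[(tert-butyldimethylsilyl)oxy]methyl}-3-methyloxiran-2-yl]methanol | OC[C@@H]1O[C@@]1(C)CO[Si](C)(C)C(C)(C)C | intermediate
6 | ethynyltrimethylsilane | C#C[Si](C)(C)C | starting material
7 | (2R,3R)-3-{[(tert-butyldimethylsilyl)oxy]methyl}-3-methyl-5-(trimethylsilyl)pent-4-yne-1,2-diol | OC[C@H](O)[C@@](C)(CO[Si](C)(C)C(C)(C)C)C#C[Si](C)(C)C | intermediate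
8 | (2R)-2-{[(tert-butyldimethylsilyl)oxy]methyl}-2-methyl-4-(trimethylsilyl)but-3-ynal | O=C[C@@](C)(CO[Si](C)(C)C(C)(C)C)C#C[Si](C)(C)C | intermediate
9 | 1-(triphenyl-λ5-phosphanylidene)propan-2-one | CC(=O)C=P(c1ccccc1)(c1ccccc1)c1ccccc1 | starting material
10 | (3E,5R)-5-{[(tert-butyldimethylsilyl)oxy]methyl}-5-methyl-7-(trimethylsilyl)hept-3-en-6-yn-2-one | CC(=O)/C=C/[C@@](C)(CO[Si](C)(C)C(C)(C)C)C#C[Si](C)(C)C | intermediate
11 | (3E,5R)-5-{[(tert-butyldimethylsilyl)oxy]methyl}-5-methylhept-3-en-6-yn-2-one | CC(=O)/C=C/[C@@](C)(CO[Si](C)(C)C(C)(C)C)C#C | intermediate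
12 | methyl 2-methyl-3-oxobutanoate | CC(=O)C(C)C(=O)OC | starting material
13 | methyl 2-diazopropanoate | COC(=O)C(C)=[N+]=[N-] | intermediate
14 | propyne | CC#C | starting material
15 | methyl (1R)-1,2-dimethylcycloprop-2-ene-1-carboxylate | COC(=O)[C@@]1(C)C(C)=C1 | intermediate
16 | (1R)-1,2-dimethylcycloprop-2-ene-1-carboxylic acid | OC(=O)[C@@]1(C)C(C)=C1 | intermediate
17 | (1R)-1,2-dimethylcycloprop-2-ene-1-carbonyl chloride | ClC(=O)[C@@]1(C)C(C)=C1 | intermediate
18 | (3E,5R)-5-{[(tert-butyldimethylsilyl)oxy]methyl}-8-[(1R)-1,2-dimethylcycloprop-2-en-1-yl]-5-methyloct-3-en-6-yne-2,8-dione | CC(=O)/C=C/[C@@](C)(CO[Si](C)(C)C(C)(C)C)C#CC(=O)[C@@]1(C)C(C)=C1 | intermediate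
19 | (3E,5S,6E)-5-{[(tert-butyldimethylsilyl)oxy]methyl}-8-[(1R)-1,2-dimethylcycloprop-2-en-1-yl]-6-methoxy-5-methylocta-3,6-diene-2,8-dione | CC(=O)/C=C/[C@@](C)(CO[Si](C)(C)C(C)(C)C)/C(OC)=C\C(=O)[C@@]1(C)C(C)=C1 | intermediate
20 | (2E,4S,5E)-4-{[(tert-butyldimethylsilyl)oxy]methyl}-1-[(1R)-1,2-dimethylcycloprop-2-en-1-yl]-3-methoxy-4-methyl-7-[(triethylsilyl)oxy]octa-2,5,7-trien-1-one | C=C(O[Si](CC)(CC)CC)/C=C/[C@@](C)(CO[Si](C)(C)C(C)(C)C)/C(OC)=C\C(=O)[C@@]1(C)C(C)=C1 | intermediate
21 | Diels–Alder adduct: cis-fused six/seven-membered bicycle with C1=C11 triethylsilyl enol ether, C3–C4–C10 cyclopropane (C2, C5 and C9 on one face), C7-methoxy C7=C8–C9(=O) and C6 CH3/CH2OTBS; C4, C5, C6 as in the target | CC(C)(C)[Si](C)(C)OC[C@]1(C)[C@@H]2C=C(O[Si](CC)(CC)CC)C[C@@]3(C)[C@@H]2[C@@]3(C)C(=O)C=C1OC | intermediate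
22 | cis-fused bicyclo[5.4.0]undecane (10,11-seco tricycle) with C1(=O)–C2=C3(CH3) enone, C7-methoxy C7=C8–C9(=O) vinylogous ester, C6 CH3/CH2OTBS and C10–H(CH3) as both epimers; C4, C5, C6 as in the target | CC(C)(C)[Si](C)(C)OC[C@]1(C)[C@@H]2CC(=O)C=C(C)[C@@H]2C(C)C(=O)C=C1OC | intermediate
23 | tricycle with the target skeleton and all ring stereocentres C4, C5, C6, C10, C11 as in the target; C1(=O)–C2=C3 enone, C7-methoxy C7=C8–C9(=O), C6 CH2OTBS | CC(C)(C)[Si](C)(C)OC[C@]1(C)[C@@H]2[C@H]3C(=O)C=C(C)[C@@H]2[C@@]3(C)C(=O)C=C1OC | intermediate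
24 | tricyclic 1,7,9-trione with free C6 CH2OH (C4, C5, C6, C10, C11 as in the target) | OC[C@]1(C)[C@@H]2[C@H]3C(=O)C=C(C)[C@@H]2[C@@]3(C)C(=O)CC1=O | intermediate
25 | tricyclic enone triol: C7–OH anti to the C6 CH2OH and trans to C9–OH, otherwise as the target without its acyl groups | OC[C@]1(C)[C@@H]2[C@H]3C(=O)C=C(C)[C@@H]2[C@@]3(C)[C@H](O)C[C@H]1O | intermediate
26 | (Z)-2-methylbut-2-enoic anhydride (angelic anhydride) | C/C=C(/C)C(=O)OC(=O)/C(C)=C\C | starting material
27 | primary mono-angelate of 25: the C6 CH2O group carries the (Z)-2-methylbut-2-enoyl group, C7–OH and C9–OH are free | C/C=C(/C)C(=O)OC[C@]1(C)[C@@H]2[C@H]3C(=O)C=C(C)[C@@H]2[C@@]3(C)[C@H](O)C[C@H]1O | intermediate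
28 | CNP0266467.1, the tris[(Z)-2-methylbut-2-enoate] of 25 | C/C=C(/C)C(=O)OC[C@]1(C)[C@@H]2[C@H]3C(=O)C=C(C)[C@@H]2[C@@]3(C)[C@H](OC(=O)/C(C)=C\C)C[C@H]1OC(=O)/C(C)=C\C | target

Totals

Total step count: 19. Longest linear sequence: 16 steps (steps 1–8, then 12–19).

The three steps most likely to fail

First risk, step 15 (oxidative closure of the cyclobutane): intermolecular enolate coupling and over-oxidation may outrun closure of the strained four-membered ring. Fallback for step 15: the oxidative coupling is replaced by an enolate alkylation that sets out from 21, obtained by stopping step 14 before the methanolysis. N-Bromosuccinimide in THF at −78 °C brominates the silyl enol ether at C11 on the face away from the cyclopropane and gives the C11 bromo ketone F1. KN(SiMe3)2 in THF (−78 to 0 °C) then enolises C1 toward C2; the retro-Michael opening of the cyclopropane releases the C10 enolate, which displaces bromide at C11 with inversion (4-exo-tet enolate alkylation to a cyclobutane with a quaternary centre). This comes back to the route at 23.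

Second risk, step 14 (cycloaddition): ring closure may take the exo, trans-fused mode, the double-bond geometry of the tether may be wrong for closure, or the cyclopropene may dimerise first.

Third risk, step 17 (relayed reduction): the enolised 1,3-diketone may take up hydride slowly or without the planned relay of facial control. Fallback for step 17: two Evans–Tishchenko reductions that set out from 24. SmI2 (30 mol %) and acetaldehyde in THF at −10 °C should first reduce C7 under direction by the CH2OH group and give the C7 alcohol with the primary acetate F2. The C7 hydroxyl then directs the same reduction of C9 and gives the 9-hydroxy diacetate F3; each hydride is delivered inside a hemiacetal chelate. K2CO3 in MeOH removes both acetates, and this comes back to the route at 25.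

Further compounds

F1 | step 15 | C11 bromo ketone of the cyclopropane-fused bicycle (Br anti to the cyclopropane; from 21) | CC(C)(C)[Si](C)(C)OC[C@]1(C)[C@@H]2[C@@H](Br)C(=O)C[C@@]3(C)[C@@H]2[C@@]3(C)C(=O)C=C1OC
F2 | step 17 | tricyclic 1,9-dione with C7–OH and C6 CH2OAc | CC(=O)OC[C@]1(C)[C@@H]2[C@H]3C(=O)C=C(C)[C@@H]2[C@@]3(C)C(=O)C[C@H]1O
F3 | step 17 | tricyclic enone with C9–OH, C7–OAc and C6 CH2OAc | CC(=O)OC[C@]1(C)[C@@H]2[C@H]3C(=O)C=C(C)[C@@H]2[C@@]3(C)[C@H](O)C[C@H]1OC(C)=O
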